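The data come from a simulation for substances that don't exist, noise included.

**Late readings.** Late in Saturday's flask [E], the concentration of E, falls just 5.00 mM from the first reading at 3.4 min to the last at 27 min, less than the 44.4 mM lost before that first reading. The early loss is what I look at.

| flask | E | X | time |
|---|---|---|---|
| Friday's | 0.0800 M | 0.0640 M |  |
| Thursday's | 0.0320 M | 0.0160 M |  |
| Sunday's | 0.0800 M | 0.0960 M |  |
| Saturday's | 0.160 M | 0.0640 M |  |
| Tuesday's | 0.0400 M | 0.0320 M | 27 min |

- Friday's run (time / min: [E] / M): 3.4: 0.0481; 6.8: 0.0470; 10: 0.0418; 14: 0.0411; 17: 0.0398; 20: 0.0385; 24: 0.0394; 27: 0.0390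
- Thursday's run (time / min: [E] / M): 3.4: 0.0263; 6.8: 0.0270; 10: 0.0261; 14: 0.0245; 17: 0.0227; 20: 0.0232; 24: 0.0229; 27: 0.0217
- Sunday's run (time / min: [E] / M): 3.4: 0.0378; 6.8: 0.0352; 10: 0.0327; 14: 0.0302; 17: 0.0300; 20: 0.0272; 24: 0.0267; 27: 0.0258
- Saturday's run (time / min: [E] / M): 3.4: 0.1156; 6.8: 0.1132; 10: 0.1112; 14: 0.1119; 17: 0.1097; 20: 0.1101; 24: 0.1091; 27: 0.1106

(standard deviation of a reading: 8 × 10⁻⁴ M)

- Overall: E + X -> Z.
- Constant volume, constant temperature.
- "The second partner" is X.
- An order is taken over about fifteen percent of the charge, up and down.

1. the power of [X] that the first rate follows, about the charge of the Friday's run; measure it at two percent of E made into Z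
2. the power of [E] that the first rate follows, about the charge of the Friday's run; measure it at two percent of E made into Z (one fixed amount of Z, the same in the runs compared)
3. E in the Tuesday's run at 27 min, as a share of the E charged
4. which of these the readings show (the product decays / two substrates go astray together / the product reacts on with the second partner / nothing beyond the main steps)

**Bench rule.** For two partners meeting, I would expect the first rate to follow the charges, with a power (reaction order) of one in each. Sunday's flask, with 1.50 times Friday's X, would then run 1.50 times as fast. Saturday's, with 2.00 times Friday's E, would run 2.00 times as fast.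

**Its border.** The rule treats the charge as free to react. But Friday's first reading is 60.1 % of the E charged, so I replace the charges by what the first reading shows.

**My reckoning.** In Friday's flask, the first [E] times the X left if each lost E took one X is 0.00154 M^2; I call this the free product. Sunday's is 0.00203 M^2 and Saturday's 0.00227 M^2. I take the rate to follow it, so the ratios to Friday's are 1.32 and 1.47. Dividing the logarithm of each ratio by that of its charge ratio gives a mean power over the whole step: 0.679 for [X], the concentration of X, and 0.553 for [E]. I commit to these, though both steps are wider than the one asked.

**The forecast.** It gives 1 for [X], 1 for [E], 55 % for Tuesday's flask, and says the product decays. On the powers it holds that “mass action gives about 1 each”, which differs from my reckoning.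

**The steps.** The readings came from these:

    E + X ⇌ J, settled at all times (13.30 M⁻¹)
    E + X → Z (1.896 M⁻¹ min⁻¹)
    Z + X → Q (2.850 M⁻¹ min⁻¹)

**What ran.** The powers are 0.78 for [X] and 0.75 for [E], against my 0.679 and 0.553 and the forecast's 1 for each. E in Tuesday's flask at 27 min is 52.5 % of its charge, and the readings show that the product reacts on with the second partner. Throughout, E and X stood in balance with J while E + X → Z ran. Z + X → Q ran on the Z so made, with X. Where two percent of Friday's E has turned, Sunday's rate is 1.3 times Friday's, beside a free-product ratio, taken from the first readings, of 1.32. Saturday's free-product ratio is 1.47, and its rate is 1.5 times Friday's.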